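## The problem

The target is a tetracyclic cage. Its core is a bicyclo[3.3.1]nonane-2,4,9-trione: C1 is the benzoyl-bearing bridgehead, C2 and C4 are ketones flanking the quaternary C3, C5 is the geranyl-bearing bridgehead, C9 is the ketone between C1 and C5, and ring A is C5–C6–C7–C8(Me2)–C1–C9. C3 and C7 are tied by the two-carbon link C10–C11 (a homoadamantane), and a cyclopentane C3–C11–C12(Me2)–C13–C14 is fused on the C3–C11 bond. Five quaternary carbons (C1, C3, C5, C8, C12) crowd the cage, so almost every bond to C1, C3 or C11 must be made next to a fully substituted neighbour. Of the five stereocentres, C1, C3, C5 and C7 are locked together by the cage, which can close in only one relative arrangement; C7, the only one that carries hydrogen and sits in a simple six-membered ring, can therefore control the other three. C11 is not fixed by the cage and must be set relative to it; the only handle is the difference between the two faces of the C10–C11 unit (C6H2 on one side, the C8 methyl groups on the other). Three features will not survive rough treatment: the geranyl chain (no hydrogenation, strong acid or radical oxidation once it is in place); the non-enolisable tricarbonyl array with benzoyl on C1 (cleaved by nucleophiles in a retro-Claisen sense); and any intermediate in which C7–H is allylic and γ to a ring A enone (epimerisation through a dienolate). The feature that opens the key step is that the trione ring C1–C2–C3–C4–C5–C9 is a ketone (C9) acylated at both α-carbons (C1 and C5) by the two carboxyl carbons (C2 and C4) of a cyclopentane-1,1-dicarboxylic acid centred on C3. With C10=C11 as a (Z)-alkene, the two ester groups sit above and below the alkene plane, directly over C6 and C8 of ring A.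

## Retrosynthesis

**24 to 21 (bonds C1–benzoyl and C5–geranyl).** Target 24 is cut first at its two labile appendages, through the C5-geranyl trione 23 back to the bare cage trione 21. Bridgehead carbanions of bicyclo[3.3.1]nonane triones are known to alkylate and acylate at carbon. Carrying either group through cage construction would expose a diene to hydride and hydrogen, or a benzoyl ketone to enolate chemistry. The forward reaction must deprotonate C5 (next to C6H2) before C1 (next to quaternary C8); benzoyl is placed last because the resulting tricarbonyl is the most fragile array.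

**21 to 20 (C10–H and C11–H).** The C11 stereocentre is removed by introducing the C10=C11 alkene, giving the didehydro trione 20. This alkene is also what makes the cage closure workable, so its reduction is placed after the closure and before geranylation. The forward step asks for hydrogen delivery to a hindered trisubstituted alkene from the face away from the C8 methyl groups.

**20 to 18 (bonds C4–C5 and C1–C2).** Both acyl–carbon bonds of the trione ring are cut, leading to the ring A enone 18 with a (Z)-cyclopentylidene bis(phenyl ester). Cutting at C2–C3 or C3–C4 instead would require acylating a hindered cyclopentyl carbanion and would break the symmetry of the malonate. Cutting at C9 would leave no simple carbonyl partner. The chosen cut removes two rings and three stereocentres at once: 18 has one stereocentre and two ordinary rings. The forward reaction needs a regiodefined C5 enolate formed without base (conjugate reduction of the enone), C-acylation through a seven-membered transition state, and then a second deprotonation at C1 by an amide strong enough to form a diketone dianion.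

**18 to 17 (bond C3–C11).** The cyclopentylidene is opened to the alkynyl malonate 17. A gold-catalysed Conia-ene closure adds the malonate carbon and hydrogen anti across the alkyne, so the (Z)-geometry follows from the mechanism. Olefination of a ketone flanked by two quaternary carbons could not give that control. The forward step is a 5-exo-dig closure onto a hindered internal alkyne.

**17 to 14 and 15 (bond C3–C14).** The malonate is detached as diphenyl malonate 15, leaving the primary iodide 14. The enone of 17 is carried as the dioxolane 16 through all basic steps and released with mild acid. The aryl esters are brought in intact because a hindered quaternary diester could not be exchanged later.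

**14 to 8 (alkyne and bond C11–C12).** Iodide 14 comes from alcohol 13 and this from the terminal alkene of enyne 11 by hydroboration. The alkyne of 11 comes from ketone 9 through its enol triflate 10; enolisation is possible only towards C10. Ketone 9 is cut at C11–C12 into the Weinreb amide 8 and a prenyl Grignard reagent, which reacts through its γ-carbon and so delivers the quaternary C12 and the vinyl group that becomes C13–C14.

**8 to 5 (oxidation level of C9).** Amide 8 comes from ester 7, the ketal of enone ester 6, and 6 from the cyclohexene ester 5 by allylic oxidation at C9. The oxidation is placed here because C7–H is then only a hindered tertiary allylic hydrogen; after the alkyne is in place it would be propargylic as well.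

**5 to 1 and 3 (bond C7–C10).** The C7–C10 bond is cut by a Johnson–Claisen rearrangement of allylic alcohol 2 with triethyl orthoacetate 3, which moves the carbinol configuration to C7 across the ring face. Alcohol 2 comes from 4,4-dimethylcyclohex-2-en-1-one 1 by CBS reduction. Geranyl bromide 22 is the fourth purchased building block.

## Roads not taken

**Alternative 1:** The cut is at C3–C11 on a saturated tether. The α-diazo ester A2 is turned by Rh2(PTTL)4, dirhodium tetrakis[N-phthaloyl-tert-leucinate] (antipode chosen to deliver A1), into the carbene at C3, which inserts into a C11–H bond and gives the trans cyclopentane ester A1 on a ketal-protected ring A.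
- Merits: C11 is set early and under catalyst control, with no alkyne, no gold step and no late hydrogenation of a hindered alkene. On control of C11 this road is better than the chosen plan, which relies on substrate-controlled hydrogen delivery.
- Weak points: the site is an unactivated methylene next to quaternary C12. A 1,2-hydride shift from C14 to the carbene and insertion into the C12 methyl groups compete. The catalyst alone must relate C11 to the remote C7.
- Further cost: A1 carries only one carboxyl carbon on C3, so C3 must still be acylated to the quaternary diester. The saturated C10–C11 tether has lost the planar (Z)-alkene that holds the two esters over C6 and C8.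
- Comparison: the chosen plan sets against the weaker control of C11 a single operation in which C7 fixes C1, C3 and C5, and a precursor in which both acyl carbons arrive in one malonate alkylation.

**Alternative 2:** The cuts are C11–C12 and C3–C14. The tertiary radical released from the N-(acyloxy)phthalimide A5 adds to the central carbon of the allene diester A4; the resulting malonyl radical is reduced to the enolate and displaces bromide, giving the saturated ring A ketone A3 with the (Z)-cyclopentylidene bis(phenyl ester).
- Merits: this is the most convergent road. The quaternary C12, the cyclopentane and the alkene form in one step, and the whole alkyne, hydroboration, iodide, alkylation and Conia-ene sequence of the chosen plan is avoided. A3 differs from 18 only at C5–C6 and could be closed to the cage by base alone. If the annulation worked, this road would be shorter.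
- Weak points: A4 is a doubly activated allene with aryl esters, strongly electrophilic and prone to oligomerise. It must be made next to the C7 stereocentre, whose hydrogen is then allenylic. The (Z)-geometry rests on steric approach of the radical anti to ring A, not on mechanism. Three events (radical release, addition, reduction with alkylation) must keep pace.
- Comparison: the chosen plan sets against the extra steps that each step to 18 is a precedented two-electron reaction with mechanism-defined geometry, and that the enone gives the first enolate regiospecifically and without base.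

**Alternative 3:** The cut is C1–C8, with ring A closed last. Co(salen), N,N′-ethylenebis(salicylideneiminato)cobalt, with PhSiH3 and an N-fluoropyridinium oxidant transfers a hydrogen atom to the isopropenyl CH2 of A7; the C8 radical is oxidised to the cation and captured by the enol carbon C1, giving the benzoylated didehydro cage A6.
- Merits: the most congested bond of the target (C1–C8, between two quaternary carbons) is made by cation capture, and benzoyl is already on C1. This avoids the hindered bridgehead benzoylation that is the weakest end-game step of the chosen plan; in that respect this road is better.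
- Weak points: A7 is itself a bridged bicyclic acyl trione with three stereocentres, to be built without the help of a preformed ring A. Its nucleophile is an ambident 2-acyl-1,3-dione enol, for which capture through oxygen to a cyclic enol ether is a known outcome. Hydrogen-atom transfer must choose the isopropenyl group over the C10=C11 alkene. Geranyl must still be introduced at C5 in the presence of the benzoyl tricarbonyl.
- Comparison: the chosen plan sets against the risk at C1 that ring A, with C8 and the C1–C8 bond, is bought, and that C7 is set by a simple Claisen shift on that ring.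

Key step: step 13

Assumption: the (S)-configured CBS catalyst is taken to give the (R)-alcohol 2, the alkenyl arm of 1 acting as the large group; descriptors on cage compounds refer to the cage locants C1–C14 defined above, not to systematic numbering.

## Route

**Step 1**
Reactants: 1 4,4-dimethylcyclohex-2-en-1-one
Product: 2 (1R)-4,4-dimethylcyclohex-2-en-1-ol
Conditions: (S)-2-methyl-CBS-oxazaborolidine (10 mol%), catecholborane, toluene, −78 °C; aq. NaOH
Reagents that add atoms: none
Why: CBS reduction; the oxazaborolidine–borane complex binds the ketone with the alkenyl arm as the large group and delivers hydride to one carbonyl face, which should set the (R)-carbinol; at −78 °C the hindered alkene is not hydroborated.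

**Step 2**
Reactants: 2 (1R)-4,4-dimethylcyclohex-2-en-1-ol; 3 triethyl orthoacetate
Product: 5 ethyl 2-[(1R)-6,6-dimethylcyclohex-2-en-1-yl]acetate, via mixed ketene acetal 4 (not isolated)
Conditions: 3 (excess), EtCO2H (cat.), 140 °C, distil off EtOH
Reagents that add atoms: none
Why: Johnson–Claisen rearrangement; the suprafacial [3,3] shift forms the C7–C10 bond on the ring face from which the oxygen leaves, so the carbinol configuration of 2 is transferred to C7 and should give (R)-5.

**Step 3**
Reactants: 5 ethyl 2-[(1R)-6,6-dimethylcyclohex-2-en-1-yl]acetate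
Product: 6 ethyl 2-[(1R)-6,6-dimethyl-4-oxocyclohex-2-en-1-yl]acetate
Conditions: Rh2(cap)4 (dirhodium tetracaprolactamate, 1 mol%), t-BuOOH (70% aq.), K2CO3, CH2Cl2, rt
Reagents that add atoms: tert-butyl hydroperoxide, CC(C)(C)OO
Why: Radical allylic C–H oxidation; the C9 methylene is the accessible allylic site, whereas the tertiary C7–H is shielded by quaternary C8 and the side chain, and the allyl radical should be trapped at its unhindered end C9, giving the enone without moving the alkene or touching C7.

**Step 4**
Reactants: 6 ethyl 2-[(1R)-6,6-dimethyl-4-oxocyclohex-2-en-1-yl]acetate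
Product: 7 ethyl 2-[(8R)-9,9-dimethyl-1,4-dioxaspiro[4.5]dec-6-en-8-yl]acetate
Conditions: (Me3SiOCH2)2, Me3SiOTf (cat.), CH2Cl2, −78 → −20 °C
Reagents that add atoms: 1,2-bis(trimethylsilyloxy)ethane, C[Si](C)(C)OCCO[Si](C)(C)C
Why: Silyl-transfer ketalisation under kinetic control; the oxocarbenium ion is captured at low temperature before the alkene can leave conjugation, so the C5=C6 position and C7 stay as they are, and the enone is masked against Grignard reagents, amide bases and borane.

**Step 5**
Reactants: 7 ethyl 2-[(8R)-9,9-dimethyl-1,4-dioxaspiro[4.5]dec-6-en-8-yl]acetate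
Product: 8 2-[(8R)-9,9-dimethyl-1,4-dioxaspiro[4.5]dec-6-en-8-yl]-N-methoxy-N-methylacetamide
Conditions: MeNH(OMe)·HCl, i-PrMgCl, THF, −20 → 0 °C
Reagents that add atoms: N,O-dimethylhydroxylamine hydrochloride, CNOC.Cl
Why: Weinreb amide formation by aminolysis of the ester with the magnesium amide made in the flask; the ketal and the alkene are inert.

**Step 6**
Reactants: 8 2-[(8R)-9,9-dimethyl-1,4-dioxaspiro[4.5]dec-6-en-8-yl]-N-methoxy-N-methylacetamide
Product: 9 1-[(8R)-9,9-dimethyl-1,4-dioxaspiro[4.5]dec-6-en-8-yl]-3,3-dimethylpent-4-en-2-one
Conditions: Me2C=CHCH2MgCl (prenylmagnesium chloride), THF, −78 → 0 °C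
Reagents that add atoms: 3-methylbut-2-en-1-ylmagnesium chloride, CC(C)=CC[Mg]Cl
Why: Grignard addition to a Weinreb amide; the allylic reagent reacts through its γ-carbon in a six-membered transition state, making the C11–C12 bond and the quaternary C12, while the chelated tetrahedral intermediate stops at the ketone and the quaternary α-carbon keeps the vinyl group out of conjugation.

**Step 7**
Reactants: 9 1-[(8R)-9,9-dimethyl-1,4-dioxaspiro[4.5]dec-6-en-8-yl]-3,3-dimethylpent-4-en-2-one
Product: 11 (8R)-8-(3,3-dimethylpent-4-en-1-yn-1-yl)-9,9-dimethyl-1,4-dioxaspiro[4.5]dec-6-ene, via (Z)-enol triflate 10 (not isolated)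
Conditions: KN(SiMe3)2, THF, −78 °C; PhNTf2; then LiN(i-Pr)2, −78 → −40 °C
Reagents that add atoms: N-phenylbis(trifluoromethanesulfonimide), O=S(=O)(N(c1ccccc1)S(=O)(=O)C(F)(F)F)C(F)(F)F (its CF3SO2 group is found in 10 only)
Why: Ketone to alkyne through an enol triflate; enolisation can only go towards C10 and gives the (Z)-enolate, so the triflate has H anti to the leaving group and anti-elimination should give the alkyne; low temperature and measured base leave the allylic and propargylic C7–H alone.

**Step 8**
Reactants: 11 (8R)-8-(3,3-dimethylpent-4-en-1-yn-1-yl)-9,9-dimethyl-1,4-dioxaspiro[4.5]dec-6-ene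
Product: 13 5-[(8R)-9,9-dimethyl-1,4-dioxaspiro[4.5]dec-6-en-8-yl]-3,3-dimethylpent-4-yn-1-ol, via B-alkyl-9-borabicyclononane 12 (not isolated)
Conditions: 9-BBN, THF, 0 °C → rt; then NaOH, H2O2, 0 °C
Reagents that add atoms: 9-borabicyclo[3.3.1]nonane, B1C2CCCC1CCC2 (in 12 only); hydrogen peroxide, OO
Why: Hydroboration–oxidation; 9-BBN should pick the monosubstituted alkene over the ring cis-alkene and the doubly hindered internal alkyne and place boron on the terminal carbon C14.

**Step 9**
Reactants: 13 5-[(8R)-9,9-dimethyl-1,4-dioxaspiro[4.5]dec-6-en-8-yl]-3,3-dimethylpent-4-yn-1-ol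
Product: 14 (8R)-8-(5-iodo-3,3-dimethylpent-1-yn-1-yl)-9,9-dimethyl-1,4-dioxaspiro[4.5]dec-6-ene
Conditions: I2, PPh3, imidazole, CH2Cl2, 0 °C → rt
Reagents that add atoms: iodine, II
Why: Appel-type iodination of a primary alcohol by SN2 displacement of the phosphonium oxide; imidazole buffers the medium so the ketal survives.

**Step 10**
Reactants: 14 (8R)-8-(5-iodo-3,3-dimethylpent-1-yn-1-yl)-9,9-dimethyl-1,4-dioxaspiro[4.5]dec-6-ene; 15 diphenyl malonate
Product: 16 diphenyl 2-{5-[(8R)-9,9-dimethyl-1,4-dioxaspiro[4.5]dec-6-en-8-yl]-3,3-dimethylpent-4-yn-1-yl}propanedioate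
Conditions: 15 (2 equiv), NaH, THF/DMF, 0 → 40 °C
Reagents that add atoms: none
Why: Malonate alkylation (SN2 at the primary iodide, bond C3–C14); the sodium enolate of the aryl malonate is a stabilised, weakly basic nucleophile and the excess of 15 should suppress dialkylation.

**Step 11**
Reactants: 16 diphenyl 2-{5-[(8R)-9,9-dimethyl-1,4-dioxaspiro[4.5]dec-6-en-8-yl]-3,3-dimethylpent-4-yn-1-yl}propanedioate
Product: 17 diphenyl 2-{5-[(1R)-6,6-dimethyl-4-oxocyclohex-2-en-1-yl]-3,3-dimethylpent-4-yn-1-yl}propanedioate
Conditions: PPTS, acetone/H2O, rt
Reagents that add atoms: water, O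
Why: Acid-catalysed hydrolysis of the allylic ketal returns the conjugated enone; pyridinium tosylate is too weak to cleave aryl esters or to enolise towards C7, and 17 is thereafter kept away from base.

**Step 12**
Reactants: 17 diphenyl 2-{5-[(1R)-6,6-dimethyl-4-oxocyclohex-2-en-1-yl]-3,3-dimethylpent-4-yn-1-yl}propanedioate
Product: 18 diphenyl (2Z)-2-{[(1S)-6,6-dimethyl-4-oxocyclohex-2-en-1-yl]methylidene}-3,3-dimethylcyclopentane-1,1-dicarboxylate
Conditions: Ph3PAuNTf2 (5 mol%), CH2Cl2, rt → 40 °C
Reagents that add atoms: none
Why: Gold-catalysed Conia-ene reaction; cationic monovalent gold activates the alkyne, the malonate enol attacks C11 anti to gold in a 5-exo-dig closure helped by the C12 gem-dimethyl group, and protodeauration with retention puts H on C10 trans to C3, so C7 ends cis to C3 (Z) by mechanism. The neutral conditions spare the C7–H, which is now doubly allylic and γ to the enone.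

**Step 13**
Reactants: 18 diphenyl (2Z)-2-{[(1S)-6,6-dimethyl-4-oxocyclohex-2-en-1-yl]methylidene}-3,3-dimethylcyclopentane-1,1-dicarboxylate
Product: 20 10,11-didehydro cage trione with H on C1 and C5 [(1R,3S,5S,7S)], via monocyclised diketo ester 19 (not isolated)
Conditions: K[HB(s-Bu)3] (1.05 equiv), THF, −78 → −20 °C; then LiN(i-Pr)2 (3 equiv), −78 → 0 °C; aq. NH4Cl
Reagents that add atoms: none
Why: Proposed new method: K[HB(s-Bu)3] adds hydride to C6 of the β-unsubstituted enone (the known conjugate reduction of cyclohexenones to potassium enolates) and so gives the C5 enolate regiospecifically and without base; this enolate attacks the phenyl ester lying on the C6 face, expels phenoxide and forms bond C4–C5 in a 7-(enolexo)-exo-trig closure of ring C3–C4–C5–C6–C7–C10–C11, giving 19 as its enolate. LiN(i-Pr)2, chosen because a diketone enolate needs an amide of this strength for its second deprotonation, then removes a C1 proton, and the terminal carbon of the dianion attacks the second ester on the C8 face (bond C1–C2), closing the trione ring C1–C2–C3–C4–C5–C9 in a 6-(enolendo)-exo-trig sense and with it the second seven-membered ring C1–C2–C3–C11–C10–C7–C8 (7-(enolexo)-exo-trig). The closest known reaction types are conjugate reduction followed by intramolecular enolate C-acylation and the γ-acylation of β-diketone dianions by aryl esters (Dieckmann and Claisen types); their union into a double cage closure is what is new. Allylic 1,3-strain across the (Z)-alkene holds C7–H in the alkene plane, so C6 and C8 lie on opposite faces, each under one ester, and both new bonds are axial on ring A and syn to the axial C7–C10 bond, the only geometry the tether allows. C5, C3 and C1 are therefore set by C7 alone, (7S) forcing (5S), (3S) and (1R), and no diastereomeric cage can close. The step needs 1,4- over 1,2-addition of hydride (bulky borohydride, unsubstituted C6), C- over O-acylation (O-attack would need a nine-membered enol lactone) and an electrophile that neither enolises nor reopens (C3 carries no hydrogen and phenoxide is a poor nucleophile).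

**Step 14**
Reactants: 20 10,11-didehydro cage trione with H on C1 and C5 [(1R,3S,5S,7S)]
Product: 21 saturated cage trione with H on C1 and C5 [(1R,3S,5S,7R,11R)]
Conditions: H2 (5 bar), Pd/C, EtOAc, rt
Reagents that add atoms: none
Why: Heterogeneous hydrogenation; syn delivery of hydrogen to the face of C10=C11 flanked by C6H2, the other face being covered by the inward C8 methyl group, should set C11 with C12 turned towards C8 and C1; no other group in 20 is reducible and the alkene cannot migrate (its only allylic hydrogen is at bridgehead C7).

**Step 15**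
Reactants: 21 saturated cage trione with H on C1 and C5 [(1R,3S,5S,7R,11R)]; 22 geranyl bromide
Product: 23 C5-geranyl cage trione with H on C1 [(1R,3R,5S,7R,11R)]
Conditions: lithium 2,2,6,6-tetramethylpiperidide (from the amine and n-BuLi, 1.1 equiv), THF, −78 °C; 22, −78 → 0 °C
Reagents that add atoms: none
Why: Bridgehead lithiation and alkylation of a bicyclo[3.3.1]nonane trione; the bulky amide should remove C5–H, flanked by two carbonyls and the open C6H2, in preference to C1–H next to quaternary C8, and the bridgehead carbanion alkylates at carbon by SN2 on the primary allylic bromide with the configuration fixed by the cage.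

**Step 16**
Reactants: 23 C5-geranyl cage trione with H on C1 [(1R,3R,5S,7R,11R)]
Product: 24 CNP0168637.1, the C1-benzoyl C5-geranyl cage trione [(1S,3S,5R,7R,11R)]
Conditions: lithium 2,2,6,6-tetramethylpiperidide (from the amine and n-BuLi), THF, −78 °C; PhCOCl, −78 → −30 °C; cold aq. NH4Cl
Reagents that add atoms: benzoyl chloride, O=C(Cl)c1ccccc1
Why: Second bridgehead lithiation at the only remaining acidic C–H (C1) and C-acylation by the acid chloride; the configuration at C1 is dictated by the cage, and a cold non-nucleophilic quench protects the new tricarbonyl array from retro-Claisen cleavage.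

## Compound list

1 | 4,4-dimethylcyclohex-2-en-1-one | CC1(C)CCC(=O)C=C1 | starting material
2 | (1R)-4,4-dimethylcyclohex-2-en-1-ol | O[C@H]1C=CC(C)(C)CC1 | intermediate
3 | triethyl orthoacetate | CCOC(C)(OCC)OCC | starting material
4 | 1-ethoxy-1-{[(1R)-4,4-dimethylcyclohex-2-en-1-yl]oxy}ethene (mixed ketene acetal, not isolated) | C=C(OCC)O[C@H]1C=CC(C)(C)CC1 | intermediate
5 | ethyl 2-[(1R)-6,6-dimethylcyclohex-2-en-1-yl]acetate | CCOC(=O)C[C@@H]1C=CCCC1(C)C | intermediate
6 | ethyl 2-[(1R)-6,6-dimethyl-4-oxocyclohex-2-en-1-yl]acetate | CCOC(=O)C[C@@H]1C=CC(=O)CC1(C)C | intermediate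
7 | ethyl 2-[(8R)-9,9-dimethyl-1,4-dioxaspiro[4.5]dec-6-en-8-yl]acetate | CCOC(=O)C[C@@H]1C=CC2(OCCO2)CC1(C)C | intermediate
8 | 2-[(8R)-9,9-dimethyl-1,4-dioxaspiro[4.5]dec-6-en-8-yl]-N-methoxy-N-methylacetamide | CON(C)C(=O)C[C@@H]1C=CC2(OCCO2)CC1(C)C | intermediate
9 | 1-[(8R)-9,9-dimethyl-1,4-dioxaspiro[4.5]dec-6-en-8-yl]-3,3-dimethylpent-4-en-2-one | C=CC(C)(C)C(=O)C[C@@H]1C=CC2(OCCO2)CC1(C)C | intermediate
10 | (1Z)-1-[(8S)-9,9-dimethyl-1,4-dioxaspiro[4.5]dec-6-en-8-yl]-3,3-dimethylpenta-1,4-dien-2-yl trifluoromethanesulfonate (not isolated) | C=CC(C)(C)/C(OS(=O)(=O)C(F)(F)F)=C/[C@@H]1C=CC2(OCCO2)CC1(C)C | intermediate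
11 | (8R)-8-(3,3-dimethylpent-4-en-1-yn-1-yl)-9,9-dimethyl-1,4-dioxaspiro[4.5]dec-6-ene | C=CC(C)(C)C#C[C@@H]1C=CC2(OCCO2)CC1(C)C | intermediate
12 | 9-{5-[(8R)-9,9-dimethyl-1,4-dioxaspiro[4.5]dec-6-en-8-yl]-3,3-dimethylpent-4-yn-1-yl}-9-borabicyclo[3.3.1]nonane (not isolated) | B1(CCC(C)(C)C#C[C@@H]2C=CC3(OCCO3)CC2(C)C)C4CCCC1CCC4 | intermediate
13 | 5-[(8R)-9,9-dimethyl-1,4-dioxaspiro[4.5]dec-6-en-8-yl]-3,3-dimethylpent-4-yn-1-ol | OCCC(C)(C)C#C[C@@H]1C=CC2(OCCO2)CC1(C)C | intermediate
14 | (8R)-8-(5-iodo-3,3-dimethylpent-1-yn-1-yl)-9,9-dimethyl-1,4-dioxaspiro[4.5]dec-6-ene | ICCC(C)(C)C#C[C@@H]1C=CC2(OCCO2)CC1(C)C | intermediate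
15 | diphenyl malonate | O=C(CC(=O)Oc1ccccc1)Oc1ccccc1 | starting material
16 | diphenyl 2-{5-[(8R)-9,9-dimethyl-1,4-dioxaspiro[4.5]dec-6-en-8-yl]-3,3-dimethylpent-4-yn-1-yl}propanedioate | O=C(Oc1ccccc1)C(CCC(C)(C)C#C[C@@H]1C=CC2(OCCO2)CC1(C)C)C(=O)Oc1ccccc1 | intermediate
17 | diphenyl 2-{5-[(1R)-6,6-dimethyl-4-oxocyclohex-2-en-1-yl]-3,3-dimethylpent-4-yn-1-yl}propanedioate | O=C(Oc1ccccc1)C(CCC(C)(C)C#C[C@@H]1C=CC(=O)CC1(C)C)C(=O)Oc1ccccc1 | intermediate
18 | diphenyl (2Z)-2-{[(1S)-6,6-dimethyl-4-oxocyclohex-2-en-1-yl]methylidene}-3,3-dimethylcyclopentane-1,1-dicarboxylate | O=C1C=C[C@@H](/C=C2/C(C)(C)CCC2(C(=O)Oc2ccccc2)C(=O)Oc2ccccc2)C(C)(C)C1 | intermediate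
19 | monocyclised diketo phenyl ester: bond C4–C5 made, C1–C2 not yet; bicyclo[4.3.1]decene with bridgeheads C5 and C7, C9 and C4 ketones, C3 carrying the remaining CO2Ph and the fused cyclopentane [(3S,5S,7S)] (not isolated) | O=C1CC(C)(C)[C@H]2C[C@@H]1C(=O)[C@]3(C(=O)Oc4ccccc4)CCC(C)(C)C3=C2 | intermediate
20 | 10,11-didehydro cage trione with H on C1 and C5 [(1R,3S,5S,7S)] | [C@@H]12C[C@H]3C=C4C(C)(C)CC[C@]4(C1=O)C(=O)[C@@H](C2=O)C3(C)C | intermediate
21 | saturated cage trione with H on C1 and C5 [(1R,3S,5S,7R,11R)] | [C@@H]12C[C@H]3C[C@@H]4C(C)(C)CC[C@]4(C1=O)C(=O)[C@@H](C2=O)C3(C)C | intermediate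
22 | geranyl bromide, (2E)-1-bromo-3,7-dimethylocta-2,6-diene | CC(C)=CCC/C(C)=C/CBr | starting material
23 | C5-geranyl cage trione with H on C1 [(1R,3R,5S,7R,11R)] | CC(C)=CCC/C(C)=C/C[C@@]12C[C@H]3C[C@@H]4C(C)(C)CC[C@]4(C1=O)C(=O)[C@@H](C2=O)C3(C)C | intermediate
24 | CNP0168637.1, the C1-benzoyl C5-geranyl cage trione [(1S,3S,5R,7R,11R)] | CC(C)=CCC/C(C)=C/C[C@@]12C[C@H]3C[C@@H]4C(C)(C)CC[C@]4(C1=O)C(=O)[C@@](C(=O)c1ccccc1)(C2=O)C3(C)C | target

## Step count and least certain steps

Total: 16 steps. Longest linear sequence: 16 steps, from 1 to 24; 3, 15 and 22 enter as purchased partners.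

**Step 13 (key step).** Most likely to go wrong: hydride may add 1,2 to the enone or reach an aryl ester, or the second closure may stall because the tri-sec-butylborane left in the flask ties up the amide and the dianion is not formed. The fallback separates the three events and uses known reactions only. It sets out from 18: conjugate reduction with [(Ph3P)CuH]6 in toluene should give, after protic work-up, the saturated ketone diphenyl (2Z)-2-{[(1S)-2,2-dimethyl-4-oxocyclohexyl]methylidene}-3,3-dimethylcyclopentane-1,1-dicarboxylate F1 (the same compound as A3). LiN(SiMe3)2 in THF at −78 → 0 °C then effects the first Dieckmann-type closure from the less hindered α-carbon C5, and 19 is isolated. LiN(i-Pr)2 (2.2 equiv) forms the dianion of 19 and closes the trione ring. The fallback comes back to the route at 20. The order in which the two α-carbons react does not affect the final cage.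

**Step 12.** Most likely to go wrong: no turnover, because the alkyne is flanked by a quaternary and a tertiary carbon and the malonate is only weakly enolised; or slow loss of C7 integrity on prolonged warming. The fallback changes from metal-catalysed protocyclisation to electrophile-driven closure. It sets out from 17: I2 with Ti(Ot-Bu)4 in CH2Cl2 should add the titanium malonate enolate and iodine anti across the alkyne, giving the vinyl iodide diphenyl (2E)-2-{iodo[(1R)-6,6-dimethyl-4-oxocyclohex-2-en-1-yl]methylidene}-3,3-dimethylcyclopentane-1,1-dicarboxylate F2. Hydrodeiodination with retention (Pd(OAc)2, PPh3, HCO2H, Et3N) comes back to the route at 18.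

**Step 3.** Most likely to go wrong: poor site selectivity, with hydrogen abstraction at the tertiary C7–H or trapping of the allyl radical at C6, and over-oxidation. The fallback brings the C9 oxygen in before the Claisen step. It sets out from 1:
- LiN(i-Pr)2 and t-BuMe2SiCl give the silyl dienol ether tert-butyl[(4,4-dimethylcyclohexa-1,5-dien-1-yl)oxy]dimethylsilane F3.
- Rubottom oxidation with m-CPBA gives racemic 6-[(tert-butyldimethylsilyl)oxy]-4,4-dimethylcyclohex-2-en-1-one F4.
- CBS reduction under catalyst control gives 6-[(tert-butyldimethylsilyl)oxy]-4,4-dimethylcyclohex-2-en-1-ol F5, with the carbinol carbon configured as in 2 and both epimers at the silyloxy carbon.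
- Johnson–Claisen rearrangement with 3 gives ethyl 2-[(1R)-4-[(tert-butyldimethylsilyl)oxy]-6,6-dimethylcyclohex-2-en-1-yl]acetate F6.
- Bu4NF gives ethyl 2-[(1R)-4-hydroxy-6,6-dimethylcyclohex-2-en-1-yl]acetate F7.
- MnO2 oxidises the allylic alcohol, and the fallback comes back to the route at 6.

**Step 14.** Most likely to go wrong: no hydrogen uptake, because the alkene is flanked by two quaternary carbons, or loss of face selectivity under forcing conditions. The fallback changes from surface hydrogenation to metal-hydride hydrogen-atom transfer. It sets out from 20: Mn(dpm)3, tris(dipivaloylmethanato)manganese, with PhSiH3 and t-BuOOH in i-PrOH transfers a hydrogen atom to C10, and the tertiary C11 radical is then quenched from the open C6 face. It comes back to the route at 21 and makes no new compound (F0).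

**Step 16.** Most likely to go wrong: incomplete deprotonation at C1 next to quaternary C8, sluggish capture of the acid chloride by the hindered carbanion, and retro-Claisen cleavage of the product on warming. The fallback replaces direct acylation by a halogen–metal exchange route. It sets out from 23: the same amide base and I2 give the C1-iodo C5-geranyl cage trione F8. Exchange with i-PrMgCl at −78 °C and addition to benzaldehyde give the C1-[hydroxy(phenyl)methyl] C5-geranyl cage trione F9 (either carbinol epimer). Dess–Martin periodinane oxidises the carbinol, and the fallback comes back to the route at 24.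

## Further compounds

F1 | step 13 | diphenyl (2Z)-2-{[(1S)-2,2-dimethyl-4-oxocyclohexyl]methylidene}-3,3-dimethylcyclopentane-1,1-dicarboxylate | O=C1CC[C@@H](/C=C2/C(C)(C)CCC2(C(=O)Oc2ccccc2)C(=O)Oc2ccccc2)C(C)(C)C1
F2 | step 12 | diphenyl (2E)-2-{iodo[(1R)-6,6-dimethyl-4-oxocyclohex-2-en-1-yl]methylidene}-3,3-dimethylcyclopentane-1,1-dicarboxylate | O=C1C=C[C@@H](/C(I)=C2/C(C)(C)CCC2(C(=O)Oc2ccccc2)C(=O)Oc2ccccc2)C(C)(C)C1
F3 | step 3 | tert-butyl[(4,4-dimethylcyclohexa-1,5-dien-1-yl)oxy]dimethylsilane | CC1(C)CC=C(O[Si](C)(C)C(C)(C)C)C=C1
F4 | step 3 | 6-[(tert-butyldimethylsilyl)oxy]-4,4-dimethylcyclohex-2-en-1-one (racemic) | CC1(C)CC(O[Si](C)(C)C(C)(C)C)C(=O)C=C1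
F5 | step 3 | 6-[(tert-butyldimethylsilyl)oxy]-4,4-dimethylcyclohex-2-en-1-ol, carbinol carbon as in 2 [(1S) by the sequence rule], both epimers at C6 | CC1(C)CC(O[Si](C)(C)C(C)(C)C)[C@@H](O)C=C1
F6 | step 3 | ethyl 2-[(1R)-4-[(tert-butyldimethylsilyl)oxy]-6,6-dimethylcyclohex-2-en-1-yl]acetate, both epimers at C4 | CCOC(=O)C[C@@H]1C=CC(O[Si](C)(C)C(C)(C)C)CC1(C)C
F7 | step 3 | ethyl 2-[(1R)-4-hydroxy-6,6-dimethylcyclohex-2-en-1-yl]acetate, both epimers at C4 | CCOC(=O)C[C@@H]1C=CC(O)CC1(C)C
F0 | step 14 | none | none
F8 | step 16 | C1-iodo C5-geranyl cage trione (cage configured as in 24) | CC(C)=CCC/C(C)=C/C[C@@]12C[C@H]3C[C@@H]4C(C)(C)CC[C@]4(C1=O)C(=O)[C@@](I)(C2=O)C3(C)C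
F9 | step 16 | C1-[hydroxy(phenyl)methyl] C5-geranyl cage trione (cage configured as in 24, carbinol carbon undefined) | CC(C)=CCC/C(C)=C/C[C@@]12C[C@H]3C[C@@H]4C(C)(C)CC[C@]4(C1=O)C(=O)[C@@](C(O)c1ccccc1)(C2=O)C3(C)C
A1 | alternative 1 | methyl (1R,2S)-2-{[(8S)-9,9-dimethyl-1,4-dioxaspiro[4.5]decan-8-yl]methyl}-3,3-dimethylcyclopentane-1-carboxylate | COC(=O)[C@@H]1CCC(C)(C)[C@H]1C[C@@H]1CCC2(CC1(C)C)OCCO2
A2 | alternative 1 | methyl 2-diazo-7-[(8R)-9,9-dimethyl-1,4-dioxaspiro[4.5]decan-8-yl]-5,5-dimethylheptanoate | COC(=O)C(=[N+]=[N-])CCC(C)(C)CC[C@@H]1CCC2(CC1(C)C)OCCO2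
A3 | alternative 2 | diphenyl (2Z)-2-{[(1S)-2,2-dimethyl-4-oxocyclohexyl]methylidene}-3,3-dimethylcyclopentane-1,1-dicarboxylate | O=C1CC[C@@H](/C=C2/C(C)(C)CCC2(C(=O)Oc2ccccc2)C(=O)Oc2ccccc2)C(C)(C)C1
A4 | alternative 2 | diphenyl 2-{2-[(1S)-2,2-dimethyl-4-oxocyclohexyl]ethenylidene}propanedioate | O=C1CC[C@@H](C=C=C(C(=O)Oc2ccccc2)C(=O)Oc2ccccc2)C(C)(C)C1
A5 | alternative 2 | 1,3-dioxoisoindolin-2-yl 4-bromo-2,2-dimethylbutanoate | O=C(ON1C(=O)c2ccccc2C1=O)C(C)(C)CCBr
A6 | alternative 3 | 10,11-didehydro cage trione with benzoyl on C1 and H on C5 (cage configured as in 24) | [C@@H]12C[C@H]3C=C4C(C)(C)CC[C@]4(C1=O)C(=O)[C@@](C(=O)c1ccccc1)(C2=O)C3(C)C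
A7 | alternative 3 | bicyclic precursor lacking the C1–C8 bond: C7 carries a prop-1-en-2-yl group, C1 (between the C9 and C2 ketones) carries benzoyl; C3, C5 and C7 as in 24 | C=C(C)[C@H]1C[C@H]2C(=O)C(C(=O)c3ccccc3)C(=O)[C@]4(CCC(C)(C)C4=C1)C2=O
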